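Retrosynthesis: the C8 O-benzyl group and the C4 carbinol mask come off first. Ring A is then cut at C8–C8a (6π electrocyclisation) and at C4a–C5 (alkenyllithium addition). This returns C5–C8 to dimethyl squarate and C4a=C8a to the alkene of a 5-iodo-2-aryl-dihydropyran. Ring C is cut at O1–C8a and C2–C3 (hetero-Diels–Alder) to veratraldehyde and Danishefsky's diene.
Enabling feature: ring A (C4a, C5, C6, C7, C8, C8a) is a hexasubstituted benzene. C5–OMe and C8–OH stand para, C6–OMe and C7–OMe lie between them, and the sixth edge C4a–C8a belongs to ring C and carries O1 on C8a. That is a mono-O-methyl 2,3-dimethoxyhydroquinone, so the four squarate carbons can be fused onto an enol-ether alkene.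
Forward order of rings: ring B is bought, ring C is made first, a cyclobutenone is hung on the future C4a as a temporary ring, and ring A arises last by its expansion.
Stereochemistry: C2 (S, as read from the target SMILES) comes from Si-face addition to the aldehyde in the catalytic asymmetric hetero-Diels–Alder step and is not touched afterwards. The C4 carbinol and the cyclobutenone C4 centres are temporary. The ketone returns only after ring A exists, and the last deprotection is neutral, so racemisation through the chalcone has no opening.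

Key step: step 6

Assumption: BINOL–Ti catalysts normally direct carbon nucleophiles to the Re face of aromatic aldehydes with the (R)-ligand, so the (S)-ligand is written for Si-face attack. The sense is to be checked on 4 and the ligand antipode exchanged if it is opposite.

Step 1
Reactants: 1 3,4-dimethoxybenzaldehyde (veratraldehyde); 2 Danishefsky's diene ((E)-1-methoxy-3-(trimethylsilyloxy)buta-1,3-diene)
Product: 4 (S)-2-(3,4-dimethoxyphenyl)-2,3-dihydro-4H-pyran-4-one, via O-silyl aldol adduct 3 (not isolated)
Conditions: (S)-BINOL (20 mol %), Ti(OiPr)4 (10 mol %), 4 Å MS, Et2O, −20 °C; then TFA (cat.), CH2Cl2, 0 °C to rt; aq NaHCO3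
Reagents that add atoms: none
Why: This is a catalytic asymmetric hetero-Diels–Alder reaction in its stepwise Mukaiyama-aldol/cyclisation form, well established for aromatic aldehydes, in which the chiral titanium complex blocks the Re face of the bound aldehyde so that the diene CH2 terminus adds to the Si face and sets C2 as S, after which acid closes the freed hydroxyl onto the methoxyvinyl ketone with loss of methanol.

Step 2
Reactants: 4 (S)-2-(3,4-dimethoxyphenyl)-2,3-dihydro-4H-pyran-4-one
Product: 5 (S)-2-(3,4-dimethoxyphenyl)-5-iodo-2,3-dihydro-4H-pyran-4-one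
Conditions: I2 (1.5 equiv), pyridine/CH2Cl2 1:1, 0 °C to rt; aq Na2S2O3
Reagents that add atoms: iodine, II
Why: This is the iodine/pyridine α-iodination of an enone, and it should be fast because C5 is the nucleophilic β-carbon of the enol ether inside the vinylogous ester, while unactivated I2 leaves the veratryl ring alone and C2 is not involved.

Step 3
Reactants: 5 (S)-2-(3,4-dimethoxyphenyl)-5-iodo-2,3-dihydro-4H-pyran-4-one
Product: 6 (2S,4S)-2-(3,4-dimethoxyphenyl)-5-iodo-3,4-dihydro-2H-pyran-4-ol (2,4-cis)
Conditions: NaBH4, CeCl3·7H2O, MeOH/CH2Cl2, −78 to −20 °C; aq NaHCO3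
Reagents that add atoms: none
Why: This is a Luche 1,2-reduction, in which hydride is delivered axially to the half-chair that keeps the C2 aryl group equatorial, so the C4 hydroxyl should end up pseudo-equatorial and cis to the aryl group (4S), a centre that is only temporary.

Step 4
Reactants: 6 (2S,4S)-2-(3,4-dimethoxyphenyl)-5-iodo-3,4-dihydro-2H-pyran-4-ol
Product: 7 (2S,4S)-4-(tert-butyldimethylsilyloxy)-2-(3,4-dimethoxyphenyl)-5-iodo-3,4-dihydro-2H-pyran
Conditions: TBSCl, imidazole, DMF, rt
Reagents that add atoms: tert-butyldimethylsilyl chloride, CC(C)(C)[Si](C)(C)Cl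
Why: This is a standard silyl ether formation under mildly basic conditions, which avoids the acid-induced allylic (Ferrier-type) ionisation of the enol-ether carbinol and gives a mask that tolerates organolithium reagents and heat.

Step 5
Reactants: 7 (2S,4S)-4-(tert-butyldimethylsilyloxy)-2-(3,4-dimethoxyphenyl)-5-iodo-3,4-dihydro-2H-pyran; 8 dimethyl squarate (3,4-dimethoxycyclobut-3-ene-1,2-dione)
Product: 11 4-[(2S,4S)-4-(tert-butyldimethylsilyloxy)-2-(3,4-dimethoxyphenyl)-3,4-dihydro-2H-pyran-5-yl]-2,3,4-trimethoxycyclobut-2-en-1-one (both epimers at cyclobutenone C4), via 5-lithiodihydropyran 9 (not isolated), via lithium alkoxide adduct 10 (not isolated)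
Conditions: t-BuLi (2.1 equiv), Et2O, −78 °C, 15 min; cannulated into 8, THF, −78 °C; MeOTf (1.5 equiv), −78 to 0 °C; aq NaHCO3
Reagents that add atoms: methyl trifluoromethanesulfonate, COS(=O)(=O)C(F)(F)F
Why: Iodine–lithium exchange, 1,2-addition of the alkenyllithium to one squarate carbonyl and capture of the alkoxide with methyl triflate make up the standard entry to 4-alkenyl-4-alkoxycyclobutenones; the exchange outruns any deprotonation at −78 °C, the second equivalent of t-BuLi destroys the tert-butyl iodide, loss of the C4 silyloxy group would need a six-ring allene, the short time at −78 °C holds back elimination of O1, and the new quaternary centre forms as a mixture that step 6 erases.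

Step 6
Reactants: 11 4-[(2S,4S)-4-(tert-butyldimethylsilyloxy)-2-(3,4-dimethoxyphenyl)-3,4-dihydro-2H-pyran-5-yl]-2,3,4-trimethoxycyclobut-2-en-1-one
Product: 14 (2S,4S)-4-(tert-butyldimethylsilyloxy)-2-(3,4-dimethoxyphenyl)-5,6,7-trimethoxychroman-8-ol, via dienylketene 12 (not isolated), via cyclohexadienone 13 (not isolated)
Conditions: toluene (degassed, 0.02 M), 110 °C, Ar
Reagents that add atoms: none
Why: Heating breaks the cyclobutenone C1–C4 bond in a conrotatory 4π electrocyclic opening to the (Z)-dienylketene 12, whose ketene carbon then bonds to the hydrogen-bearing pyran C6 in a disrotatory 6π electrocyclisation (the C8–C8a bond of the target) to give the cyclohexa-2,4-dienone 13, and a proton shift from C8a to the carbonyl oxygen delivers the phenol 14. The closest known reaction type is the Moore ring expansion of squarate-derived 4-alkenyl- and 4-(hetero)aryl-4-alkoxycyclobutenones to hydroquinone monoethers, which tolerates heteroatom-substituted 2π partners. One ring is closed, the six-membered ring A, by 6π electrocyclisation (formally 6-endo at the ketene carbon) across the cis-locked C4a=C8a alkene of ring C, while the four-membered ring is consumed. No lasting stereocentre is made, because C8a of 13 is flattened by tautomerisation, the epimeric cyclobutenone C4 becomes the sp2 carbon C5, and C2 and C4 are spectators. The step needs the pyranyl group to rotate inward toward the ketene, and this is secured by the donor methoxy group on the same carbon, which rotates outward by torquoselectivity, while a ketene of the wrong geometry can only re-close. Regiochemistry is built in, since the methylated carbinol carbon becomes C5–OMe, the two squarate methoxy carbons become C6 and C7 and the ketene carbonyl becomes the free C8–OH next to O1, and degassed solvent protects the oxidisable product.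

Step 7
Reactants: 14 (2S,4S)-4-(tert-butyldimethylsilyloxy)-2-(3,4-dimethoxyphenyl)-5,6,7-trimethoxychroman-8-ol
Product: 15 (2S,4S)-8-benzyloxy-4-(tert-butyldimethylsilyloxy)-2-(3,4-dimethoxyphenyl)-5,6,7-trimethoxychroman
Conditions: BnBr, K2CO3, DMF, rt, Ar
Reagents that add atoms: benzyl bromide, BrCc1ccccc1
Why: This is a Williamson etherification of the only acidic hydroxyl, and it caps the hydroquinone monoether (C8–OH para to C5–OMe) before an oxidant is used in step 9 without disturbing the silyl ether.

Step 8
Reactants: 15 (2S,4S)-8-benzyloxy-4-(tert-butyldimethylsilyloxy)-2-(3,4-dimethoxyphenyl)-5,6,7-trimethoxychroman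
Product: 16 (2S,4S)-8-benzyloxy-2-(3,4-dimethoxyphenyl)-5,6,7-trimethoxychroman-4-ol
Conditions: TBAF, THF, 0 °C to rt
Reagents that add atoms: none
Why: This is a fluoride-induced cleavage of a secondary silyl ether, chosen over acid because the C4–O bond sits on a very electron-rich arene (O1, C5–OMe and C7–OMe all conjugate with it) and would ionise under acidic desilylation.

Step 9
Reactants: 16 (2S,4S)-8-benzyloxy-2-(3,4-dimethoxyphenyl)-5,6,7-trimethoxychroman-4-ol
Product: 17 (S)-8-benzyloxy-2-(3,4-dimethoxyphenyl)-5,6,7-trimethoxychroman-4-one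
Conditions: Dess–Martin periodinane, NaHCO3, CH2Cl2, 0 °C to rt
Reagents that add atoms: none
Why: This is a buffered Dess–Martin oxidation of a benzylic secondary alcohol, which removes the temporary C4 centre under near-neutral conditions, so neither ionisation at C4 nor base-induced ring opening at C2 should occur.

Step 10
Reactants: 17 (S)-8-benzyloxy-2-(3,4-dimethoxyphenyl)-5,6,7-trimethoxychroman-4-one
Product: 18 (S)-8-hydroxy-2-(3,4-dimethoxyphenyl)-5,6,7-trimethoxychroman-4-one (target)
Conditions: H2 (1 atm), 10 % Pd/C, EtOAc, rt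
Reagents that add atoms: none
Why: This is a catalytic hydrogenolysis of an aryl benzyl ether, routine on flavanones, which is faster than attack on the electron-rich aryl ketone or on the C2–O1 bond and involves neither acid nor base, so the retro-oxa-Michael path to the chalcone stays closed and C2 remains S.

Compound list
1 | 3,4-dimethoxybenzaldehyde (veratraldehyde) | COc1ccc(C=O)cc1OC | starting material
2 | Danishefsky's diene, (E)-1-methoxy-3-(trimethylsilyloxy)buta-1,3-diene | CO/C=C/C(=C)O[Si](C)(C)C | starting material
3 | (S,E)-5-(3,4-dimethoxyphenyl)-1-methoxy-5-(trimethylsilyloxy)pent-1-en-3-one (not isolated) | COc1ccc([C@H](CC(=O)/C=C/OC)O[Si](C)(C)C)cc1OC | intermediate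
4 | (S)-2-(3,4-dimethoxyphenyl)-2,3-dihydro-4H-pyran-4-one | COc1ccc([C@@H]2CC(=O)C=CO2)cc1OC | intermediate
5 | (S)-2-(3,4-dimethoxyphenyl)-5-iodo-2,3-dihydro-4H-pyran-4-one | COc1ccc([C@@H]2CC(=O)C(I)=CO2)cc1OC | intermediate
6 | (2S,4S)-2-(3,4-dimethoxyphenyl)-5-iodo-3,4-dihydro-2H-pyran-4-ol (2,4-cis) | COc1ccc([C@@H]2C[C@H](O)C(I)=CO2)cc1OC | intermediate
7 | (2S,4S)-4-(tert-butyldimethylsilyloxy)-2-(3,4-dimethoxyphenyl)-5-iodo-3,4-dihydro-2H-pyran | COc1ccc([C@@H]2C[C@H](O[Si](C)(C)C(C)(C)C)C(I)=CO2)cc1OC | intermediate
8 | dimethyl squarate (3,4-dimethoxycyclobut-3-ene-1,2-dione) | COC1=C(OC)C(=O)C1=O | starting material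
9 | (2S,4S)-4-(tert-butyldimethylsilyloxy)-2-(3,4-dimethoxyphenyl)-5-lithio-3,4-dihydro-2H-pyran (not isolated) | COc1ccc([C@@H]2C[C@H](O[Si](C)(C)C(C)(C)C)C([Li])=CO2)cc1OC | intermediate
10 | lithium alkoxide of the 4-hydroxy-2,3-dimethoxy-4-(dihydropyran-5-yl)cyclobut-2-enone (not isolated) | COc1ccc([C@@H]2C[C@H](O[Si](C)(C)C(C)(C)C)C(C3(O[Li])C(OC)=C(OC)C3=O)=CO2)cc1OC | intermediate
11 | 4-[(2S,4S)-4-(tert-butyldimethylsilyloxy)-2-(3,4-dimethoxyphenyl)-3,4-dihydro-2H-pyran-5-yl]-2,3,4-trimethoxycyclobut-2-en-1-one (epimers at cyclobutenone C4) | COc1ccc([C@@H]2C[C@H](O[Si](C)(C)C(C)(C)C)C(C3(OC)C(OC)=C(OC)C3=O)=CO2)cc1OC | intermediate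
12 | (Z)-4-[(2S,4S)-4-(tert-butyldimethylsilyloxy)-2-(3,4-dimethoxyphenyl)-3,4-dihydro-2H-pyran-5-yl]-2,3,4-trimethoxybuta-1,3-dien-1-one, the dienylketene (not isolated) | COc1ccc([C@@H]2C[C@H](O[Si](C)(C)C(C)(C)C)C(/C(OC)=C(OC)\C(OC)=C=O)=CO2)cc1OC | intermediate
13 | (2S,4S)-4-(tert-butyldimethylsilyloxy)-2-(3,4-dimethoxyphenyl)-5,6,7-trimethoxy-2,3,4,8a-tetrahydro-8H-chromen-8-one, C8a undefined (not isolated) | COc1ccc([C@@H]2C[C@H](O[Si](C)(C)C(C)(C)C)C3=C(OC)C(OC)=C(OC)C(=O)C3O2)cc1OC | intermediate
14 | (2S,4S)-4-(tert-butyldimethylsilyloxy)-2-(3,4-dimethoxyphenyl)-5,6,7-trimethoxychroman-8-ol | COc1ccc([C@@H]2C[C@H](O[Si](C)(C)C(C)(C)C)c3c(OC)c(OC)c(OC)c(O)c3O2)cc1OC | intermediate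
15 | (2S,4S)-8-benzyloxy-4-(tert-butyldimethylsilyloxy)-2-(3,4-dimethoxyphenyl)-5,6,7-trimethoxychroman | COc1ccc([C@@H]2C[C@H](O[Si](C)(C)C(C)(C)C)c3c(OC)c(OC)c(OC)c(OCc4ccccc4)c3O2)cc1OC | intermediate
16 | (2S,4S)-8-benzyloxy-2-(3,4-dimethoxyphenyl)-5,6,7-trimethoxychroman-4-ol | COc1ccc([C@@H]2C[C@H](O)c3c(OC)c(OC)c(OC)c(OCc4ccccc4)c3O2)cc1OC | intermediate
17 | (S)-8-benzyloxy-2-(3,4-dimethoxyphenyl)-5,6,7-trimethoxychroman-4-one | COc1ccc([C@@H]2CC(=O)c3c(OC)c(OC)c(OC)c(OCc4ccccc4)c3O2)cc1OC | intermediate
18 | (S)-8-hydroxy-2-(3,4-dimethoxyphenyl)-5,6,7-trimethoxychroman-4-one | COc1ccc([C@@H]2CC(=O)c3c(c(O)c(OC)c(OC)c3OC)O2)cc1OC | target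

Total step count: 10. Longest linear sequence: 10 steps (1 to 18); dimethyl squarate enters as bought.

Steps most likely to fail

Risk 1, step 5. In the alkenyllithium the C–Li bond lies anti-periplanar to the ring C6–O1 bond. Ring-opening β-elimination to an alkynyl alkoxide can therefore compete with addition as soon as the temperature drifts. Capture of the hindered tertiary alkoxide by methyl triflate may also stay incomplete. The fallback sets out from 7 and comes back at 11. It replaces the carbanion itself and takes the one-pot operation apart. Iodine–magnesium exchange with the turbo-Grignard reagent (iPrMgCl·LiCl, THF, −20 °C) should give the more covalent alkenylmagnesium chloride F1. Alkenylmagnesium reagents with a β-oxygen are known to persist at such temperatures. Addition to 8 at −40 °C and an NH4Cl quench should give the isolable tertiary carbinol 4-hydroxy-2,3-dimethoxy-4-(dihydropyran-5-yl)cyclobut-2-enone F2. This is then methylated in a separate operation (MeI, Ag2O, K2CO3, 1,4-dioxane, rt) to 11.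

Risk 2, step 6. Three processes may interfere.
- The neighbouring silyloxy group may twist the dienylketene, because peri strain develops between C4–O and the emerging C5–OMe. This would slow the 6π closure enough for ketene dimerisation or capture by adventitious nucleophiles to take over.
- At reflux the newly formed, very electron-rich benzylic C4–O bond may ionise with loss of silanol.
- Aerial oxidation of the hydroquinone monoether is a further drain.

The fallback sets out from 11 and comes back at 18. The ketone is unveiled before the annulation instead of after it. Buffered desilylation (TBAF/AcOH, THF, 0 °C) should give the allylic alcohol 4-[(2S,4S)-2-(3,4-dimethoxyphenyl)-4-hydroxy-3,4-dihydro-2H-pyran-5-yl]-2,3,4-trimethoxycyclobut-2-enone F3. Oxidation (Dess–Martin periodinane, NaHCO3, CH2Cl2, or MnO2) should then give the enone 4-[(S)-2-(3,4-dimethoxyphenyl)-4-oxo-3,4-dihydro-2H-pyran-5-yl]-2,3,4-trimethoxycyclobut-2-enone F4. Heating F4 in degassed toluene should run the same opening/closure cascade and give 18 directly.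

With an sp2 carbon at C4 the peri strain and the ionisable group are both gone, and no phenol protection is needed. The price is that the 2π partner is now a push–pull alkene and the finished flavanone is exposed to 110 °C. For that reason this order is held in reserve.

Risk 3, step 1. The electron-rich aldehyde is a sluggish electrophile, so an uncatalysed or achiral-titanium background reaction may erode the facial selectivity on which every later compound depends. The fallback no longer asks the catalyst alone for enantiopurity. Material of insufficient enantiomeric purity is carried unchanged through steps 2 and 3. The fallback then sets out from 6 and comes back at 6, before step 4. It is a lipase-catalysed acylation (Candida antarctica lipase B or Pseudomonas cepacia lipase, vinyl acetate, MTBE, rt), a kinetic resolution well known for 2-halocycloalk-2-enols. By Kazlauskas' rule it should acylate the (4R)-configured minor enantiomer to (2R,4R)-4-acetoxy-2-(3,4-dimethoxyphenyl)-5-iodo-3,4-dihydro-2H-pyran F5. F5 is removed by chromatography and the unreacted (2S,4S)-alcohol 6 goes on. In the limit the same operation resolves fully racemic material made with an achiral Lewis acid.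

Further compounds
F1 | step 5 | [(2S,4S)-4-(tert-butyldimethylsilyloxy)-2-(3,4-dimethoxyphenyl)-3,4-dihydro-2H-pyran-5-yl]magnesium chloride | COc1ccc([C@@H]2C[C@H](O[Si](C)(C)C(C)(C)C)C([Mg]Cl)=CO2)cc1OC
F2 | step 5 | 4-[(2S,4S)-4-(tert-butyldimethylsilyloxy)-2-(3,4-dimethoxyphenyl)-3,4-dihydro-2H-pyran-5-yl]-4-hydroxy-2,3-dimethoxycyclobut-2-en-1-one | COc1ccc([C@@H]2C[C@H](O[Si](C)(C)C(C)(C)C)C(C3(O)C(OC)=C(OC)C3=O)=CO2)cc1OC
F3 | step 6 | 4-[(2S,4S)-2-(3,4-dimethoxyphenyl)-4-hydroxy-3,4-dihydro-2H-pyran-5-yl]-2,3,4-trimethoxycyclobut-2-en-1-one | COc1ccc([C@@H]2C[C@H](O)C(C3(OC)C(OC)=C(OC)C3=O)=CO2)cc1OC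
F4 | step 6 | 4-[(S)-2-(3,4-dimethoxyphenyl)-4-oxo-3,4-dihydro-2H-pyran-5-yl]-2,3,4-trimethoxycyclobut-2-en-1-one | COc1ccc([C@@H]2CC(=O)C(C3(OC)C(OC)=C(OC)C3=O)=CO2)cc1OC
F5 | step 1 | (2R,4R)-4-acetoxy-2-(3,4-dimethoxyphenyl)-5-iodo-3,4-dihydro-2H-pyran | COc1ccc([C@H]2C[C@@H](OC(C)=O)C(I)=CO2)cc1OC
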